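The numbers in the tables were computed for substances that don't exist, noise included.

Once the starting material is gone, intermediate A, intermediate B, target and isomer share a constant sum. So the target moves by two flows: in from intermediate B, out to the isomer. Compare them at one moment, then ask how the comparison drifts.

| flask | starting material | protic impurity | remark | time |
|---|---|---|---|---|
| Sunday's | 1 M | 0.070 M | run made earlier |  |
| Friday's | 1 M | 0.11 M | run made earlier |  |
| teal | 1.0 M | 0.0500 M |  | 48 h |
| violet | 1.0 M | 0.0500 M |  | 96 h |

| run | time / h | target / % | isomer of the product / % | intermediate B / % | starting material / % | intermediate A / % |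
|---|---|---|---|---|---|---|
| Sunday's | 3.00 | 0 | 2 | 11 | 17 | 72 |
| Sunday's | 10.0 | 2 | 1 | 38 | 0 | 55 |
| Sunday's | 20.0 | 11 | 0 | 51 | 0 | 35 |
| Sunday's | 25.0 | 15 | 3 | 52 | 0 | 28 |
| Sunday's | 40.0 | 22 | 3 | 55 | 0 | 11 |
| Sunday's | 48.0 | 27 | 6 | 51 | 0 | 11 |
| Friday's | 3.00 | 1 | 0 | 11 | 16 | 65 |
| Friday's | 10.0 | 4 | 0 | 33 | 0 | 54 |
| Friday's | 20.0 | 10 | 1 | 52 | 0 | 30 |
| Friday's | 25.0 | 14 | 2 | 50 | 2 | 23 |
| Friday's | 40.0 | 25 | 2 | 52 | 0 | 15 |
| Friday's | 48.0 | 27 | 6 | 47 | 1 | 13 |

(scatter of a reading: 1.5 percentage points)

- candidate steps: starting material -> intermediate B; intermediate A <-> intermediate B; starting material -> intermediate A; starting material + protic impurity -> quenched substrate; target <-> isomer of the product; intermediate B -> target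

- which of these there is most of at the end, counted by the starting material in it, teal (target / isomer of the product / intermediate B / intermediate A)
- which of these there is most of at the end, counted by the starting material in it, violet (target / isomer of the product / intermediate B / intermediate A)
- the largest of these amounts at the end, in percent of the starting material charged, teal
- the largest of these amounts at the end, in percent of the starting material charged, violet

Read a rate constant for each flow from the two runs. Products gained between 20.0 h and 48.0 h, over the mean intermediate B, give 0.0156 /h for intermediate B to target. Isomer against target, taken as a straight rise from zero, gives 0.00926 /h. Their quotient, 0.592, is the leak factor. Multiply it by target over intermediate B and you have the leak ratio, the target's outflow over its inflow, with the way back left out.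

Take the protic impurity first. Its charge of 0.0500 M is much less than the 1.0 M of starting material. By hand, it takes from the charge before the pool splits, so target and intermediate B shrink together and the ratio stays. Sunday's and Friday's runs both read 27% target at 48.0 h.

Then take the time. At 48.0 h the runs average 27.0% target, 49.0% intermediate B and 12.0% intermediate A. So the leak ratio is 0.326, less than one. My reckoning lets the pool of both intermediates drain for another 48.0 h. It estimates intermediate B at 26.8% and target at 40.5% for violet, with the leak ratio at 0.895.

The forecast says intermediate B at 51% (47% to 55%) for teal, and target at 46% (39% to 53%) for violet. Its ground for the outflow is “Isomer against the integral of target gives about 0.008 /h”. Its violet target stands higher than my 40.5%.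

Teal gives intermediate B at 50.2%, and violet gives target at 38.8%, below the forecast. On these amounts the leak ratio is 0.330 in teal and 0.834 in violet. The same flask as teal, charged with 0.20 M of protic impurity, holds 25.2% target and 45.1% intermediate B at 48.0 h, a leak ratio of 0.331.

    starting material → intermediate B (k = 4.60 × 10⁻⁴ /min)
    intermediate A ⇌ intermediate B (K = 8.70, k = 9.90 × 10⁻⁴ /min)
    starting material → intermediate A (k = 0.00930 /min)
    starting material + protic impurity → quenched substrate (k = 0.0120 /M/min)
    target ⇌ isomer of the product (K = 26.0, k = 1.90 × 10⁻⁴ /min)
    intermediate B → target (k = 2.70 × 10⁻⁴ /min)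

Violet has not come to rest. It still holds 27.5% intermediate B, and the isomer stands at 25.9%. This is kinetic against thermodynamic control: left in violet until 960 h, intermediate B is down to 0%, target has fallen to 3.58%, and the isomer has reached 92.9%, a ratio to target of 25.9.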